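**Assumption:** natural-source (2S)-(–)-homoeriodictyol is bought as the single enantiomer. Its ee is checked by chiral HPLC on receipt and again on the final product.

## Retrosynthetic overview
1. Target 7 comes from diacetate 6 by removing the two aryl acetates (7-O and 4'-O) without base.
2. The C6–CMe2 bond comes from an aromatic Claisen [3,3] shift of the 5-O-prenyl ether 4. Allyl inversion turns prenyl into 1,1-dimethylallyl, and C6 is the only open ortho position to O5 because the other is C4a.
3. Ether 4 comes from a Mitsunobu coupling of prenol 3 with the chelated 5-OH of 2, and 2 comes from selective 7,4'-diacetylation of (2S)-homoeriodictyol 1.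
4. No ring is built. Rings A, B and C and the C2 (S) centre arrive intact in 1, and every step stays non-basic so the pyranone never opens to the chalcone.

## Route

Step 1
Reactants: 1 (2S)-homoeriodictyol
Product: 2 (2S)-7,4'-di-O-acetylhomoeriodictyol (5-OH free)
Conditions: Ac2O (2.2 equiv), pyridine, 0 °C → rt, 1–2 h
Reagents that add atoms: acetic anhydride, CC(=O)OC(C)=O
Why: In this chemoselective O-acetylation the free 7- and 4'-phenols acylate fast while the 5-OH, hydrogen-bonded to the C4 carbonyl, stays untouched at 2.2 equiv, and the weak base at or below rt does not open the pyranone, so C2 keeps its purchased S configuration.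

Step 2
Reactants: 2 (2S)-7,4'-di-O-acetylhomoeriodictyol; 3 3-methylbut-2-en-1-ol (prenol)
Product: 4 (2S)-7,4'-di-O-acetyl-5-O-prenylhomoeriodictyol
Conditions: PPh3 (1.5 equiv), DIAD (1.5 equiv), THF, 0 °C → rt, 12 h
Reagents that add atoms: 3-methylbut-2-en-1-ol (compound 3), CC(C)=CCO
Why: This Mitsunobu etherification alkylates the only remaining phenol by SN2 at the primary carbon of prenol under near-neutral conditions that spare the aryl acetates and leave C2 untouched.

Step 3
Reactants: 4 (2S)-7,4'-di-O-acetyl-5-O-prenylhomoeriodictyol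
Product: 6 (2S)-7,4'-di-O-acetyl-6-(1,1-dimethylallyl)homoeriodictyol, via C6-cyclohexadienone 5 (not isolated)
Conditions: Eu(fod)3 (10 mol %), CHCl3, 45–50 °C, Ar, 24–36 h; SiO2 chromatography to remove the 8-prenyl isomer
Reagents that add atoms: none
Why: In this aromatic Claisen rearrangement ([3,3]-sigmatropic shift) achiral Eu(III), chelated between C4=O and O5, lowers the barrier so the prenyl group transfers with allyl inversion to C6, dienone 5 tautomerises to phenol 6 (the lowest workable temperature favours this proton shift over the follow-on Cope shift to C8), and no lasting stereocentre is made while C2 is untouched under neutral conditions.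

Step 4
Reactants: 6 (2S)-7,4'-di-O-acetyl-6-(1,1-dimethylallyl)homoeriodictyol
Product: 7 (2S)-5,7-dihydroxy-2-(4-hydroxy-3-methoxyphenyl)-6-(2-methylbut-3-en-2-yl)chroman-4-one (target)
Conditions: HCl (ca. 0.3 M, catalytic) in MeOH, 0 °C → rt, 8–12 h, N2
Reagents that add atoms: none
Why: This acid-catalysed transesterification (methanolysis) frees both phenols without generating phenoxides, which shuts off the retro-oxa-Michael/quinone-methide ring opening that racemises 4'-hydroxyflavanones, and dilute acid at rt does not protonate the monosubstituted vinyl group.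

## Compound list
1 | (2S)-homoeriodictyol, (2S)-5,7-dihydroxy-2-(4-hydroxy-3-methoxyphenyl)chroman-4-one | O=C1C[C@@H](c2ccc(O)c(OC)c2)Oc2cc(O)cc(O)c12 | starting material
2 | (2S)-7,4'-di-O-acetylhomoeriodictyol | O=C1C[C@@H](c2ccc(OC(C)=O)c(OC)c2)Oc2cc(OC(C)=O)cc(O)c12 | intermediate
3 | 3-methylbut-2-en-1-ol (prenol) | CC(C)=CCO | starting material
4 | (2S)-7,4'-di-O-acetyl-5-O-prenylhomoeriodictyol | O=C1C[C@@H](c2ccc(OC(C)=O)c(OC)c2)Oc2cc(OC(C)=O)cc(OCC=C(C)C)c12 | intermediate
5 | C6-cyclohexadienone: 6-H, 6-(1,1-dimethylallyl), C5=O, C4a=C8a, C7=C8; transient C6 epimer mixture, 2S | C=CC(C)(C)C1C(=O)C2=C(C=C1OC(C)=O)O[C@H](c1ccc(OC(C)=O)c(OC)c1)CC2=O | intermediate (not isolated)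
6 | (2S)-7,4'-di-O-acetyl-6-(1,1-dimethylallyl)homoeriodictyol | C=CC(C)(C)c1c(OC(C)=O)cc2c(c1O)C(=O)C[C@@H](c1ccc(OC(C)=O)c(OC)c1)O2 | intermediate
7 | (2S)-6-(1,1-dimethylallyl)homoeriodictyol | C=CC(C)(C)c1c(O)cc2c(c1O)C(=O)C[C@@H](c1ccc(O)c(OC)c1)O2 | target

## Totals
Total steps: 4. Longest linear sequence: 4.

## Three steps most likely to fail

**Step 3 (Claisen stops at C6, or runs on by Cope shift to the 8-prenyl isomer).**
- The risk is that dienone 5 undergoes the Cope shift faster than it aromatises, so 6 becomes the minor product.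
- The fallback sets out from 4 and comes back at 7. It rearranges a substrate whose dienone aromatises much faster.
- The activated 7-acetate alone is removed by thiolysis (PhSH, cat. imidazole, NMP, 0 °C). This gives (2S)-4'-O-acetyl-5-O-prenylhomoeriodictyol F1.
- Eu(fod)3 in CHCl3 then takes F1 through the 7-hydroxy dienone F2. This is an enolised cyclic 1,3-dione whose C6–H is far more acidic, and its 7-substituent is smaller.
- F2 therefore collapses to (2S)-4'-O-acetyl-6-(1,1-dimethylallyl)homoeriodictyol F3 before the Cope shift can compete.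
- Methanolysis of the single remaining acetate under the step 4 conditions gives 7.

**Step 4 (deacetylation with erosion of ee, or acid-induced dihydrofuran closure onto the vinyl group).**
- The fallback sets out from 1 and comes back at 7. It swaps esters for silyl ethers, so the last step is a buffered fluoride cleavage.
- TBSCl (2.2 equiv) and imidazole in CH2Cl2 at 0 °C give (2S)-7,4'-bis-O-TBS-homoeriodictyol F4.
- Mitsunobu coupling with 3 gives the 5-O-prenyl ether F5.
- Eu(fod)3 rearranges F5 through the silylated dienone F6 to (2S)-7,4'-bis-O-TBS-6-(1,1-dimethylallyl)homoeriodictyol F7.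
- Et3N·3HF in THF at 0 °C → rt releases 7.
- The cost is that the bulkier 7-O-silyl group is expected to divert more material to the C8 product.

**Step 2 (prenol-specific trouble in the Mitsunobu).**
- Possible failures are SN2' attack giving the tertiary ether, and ionisation or isoprene loss.
- The fallback sets out from 2 and comes back at 4. It builds the trisubstituted alkene after the C–O bond is in place.
- Mitsunobu coupling of 2 with allyl alcohol gives (2S)-7,4'-di-O-acetyl-5-O-allylhomoeriodictyol F8.
- Olefin cross-metathesis of F8 with excess 2-methyl-2-butene (Grubbs II, 3–5 mol %, CH2Cl2, 40 °C) converts O-allyl into O-prenyl, which is 4.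

## Further compounds
F1 | step 3 | (2S)-4'-O-acetyl-5-O-prenylhomoeriodictyol | O=C1C[C@@H](c2ccc(OC(C)=O)c(OC)c2)Oc2cc(O)cc(OCC=C(C)C)c12
F2 | step 3 | 7-hydroxy C6-cyclohexadienone (transient, C6 epimers, 2S) | C=CC(C)(C)C1C(=O)C2=C(C=C1O)O[C@H](c1ccc(OC(C)=O)c(OC)c1)CC2=O
F3 | step 3 | (2S)-4'-O-acetyl-6-(1,1-dimethylallyl)homoeriodictyol | C=CC(C)(C)c1c(O)cc2c(c1O)C(=O)C[C@@H](c1ccc(OC(C)=O)c(OC)c1)O2
F4 | step 4 | (2S)-7,4'-bis-O-TBS-homoeriodictyol | O=C1C[C@@H](c2ccc(O[Si](C)(C)C(C)(C)C)c(OC)c2)Oc2cc(O[Si](C)(C)C(C)(C)C)cc(O)c12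
F5 | step 4 | (2S)-7,4'-bis-O-TBS-5-O-prenylhomoeriodictyol | O=C1C[C@@H](c2ccc(O[Si](C)(C)C(C)(C)C)c(OC)c2)Oc2cc(O[Si](C)(C)C(C)(C)C)cc(OCC=C(C)C)c12
F6 | step 4 | silylated C6-cyclohexadienone (transient, C6 epimers, 2S) | C=CC(C)(C)C1C(=O)C2=C(C=C1O[Si](C)(C)C(C)(C)C)O[C@H](c1ccc(O[Si](C)(C)C(C)(C)C)c(OC)c1)CC2=O
F7 | step 4 | (2S)-7,4'-bis-O-TBS-6-(1,1-dimethylallyl)homoeriodictyol | C=CC(C)(C)c1c(O[Si](C)(C)C(C)(C)C)cc2c(c1O)C(=O)C[C@@H](c1ccc(O[Si](C)(C)C(C)(C)C)c(OC)c1)O2
F8 | step 2 | (2S)-7,4'-di-O-acetyl-5-O-allylhomoeriodictyol | O=C1C[C@@H](c2ccc(OC(C)=O)c(OC)c2)Oc2cc(OC(C)=O)cc(OCC=C)c12
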